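## The problem

Guaiane numbering is used throughout. C1–C5 form the cyclopentenone: C1 is the ring-fusion methine, C2 a methylene, C3 the ketone, C4 the methyl-bearing alkene carbon and C5 the alkene carbon at the fusion. C5–C6–C7–C8–C9–C10–C1 form the seven-membered ring. C7 carries C11 (the 2-acetoxypropan-2-yl carbon), C8 the propanoate and C10 a methyl group.

Target 25 is a 5–7 fused hydroazulenone whose rings share the C1–C5 bond, with the enone double bond at the fusion. It has four stereocentres, (1R,7S,8R,10S), grouped as two vicinal pairs, C1/C10 and C7/C8. H-1, the C10 methyl, the C8 oxygen and C11 all lie on one face of the seven-membered ring. The pairs are separated by the C9 methylene and by sp2 C5, so neither can be trusted to direct the other across a flexible ring. C10 can control C1 if both arise in one bond formation, and C8 can control C7 as an allylic stereocentre. C8 itself needs an external reagent, because C10 is 1,3 to it and carries no heteroatom.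

The fragile points are C1–H (γ to the enone, epimerisable through the dienolate), the tertiary C11 acetate (elimination, ionisation) and the two different esters on a 1,3-related secondary/tertiary diol (acyl migration). The acyl groups therefore belong at the very end.

The enabling feature is at the ring fusion. C5 is a fully substituted alkene carbon that can be carried as a vinyl bromide, and its neighbour C6 is a plain methylene attached to the C7 stereocentre. C5–C6 is thus an sp2–sp3 bond whose alkyl half can come from hydroboration of a C6=C7 methylidene, and that hydroboration creates C7 at the same time.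

## Retrosynthesis

**Acyl C–O bonds and the C3 oxidation level (25 ⇒ 24 ⇒ 23 ⇒ 22 ⇒ 21).** The acetate and propanoate are cut first and the enone is traced to an allylic silyl ether. This keeps esters and the enone away from the organolithium, hydride and borane steps. MnO2 can pick the allylic C3 hydroxyl out of triol 22, and the secondary C8 hydroxyl of 23 can be acylated before the tertiary one of 24. The precursor 21 is a tris-silyl ether with all four ring stereocentres in place, so the forward steps are only deprotection, one oxidation and two acylations.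

**C5–C6 (21 ⇒ 19, through borane 20).** Cutting C6–C7 or C7–C8 would require an enolate or carbonyl-addition closure of a seven-membered ring that makes stereocentres during the closure. Cutting C1–C10 or C9–C10 would destroy the easily made C1/C10 pair. The C5–C6 cut instead opens the ring to a monocyclic cyclopentenyl bromide 19 with an acyclic chain and removes the C7 stereocentre. The forward reaction must hydroborate C6=C7 with boron on C6 and hydrogen on the correct face of C7, then couple C6 to C5 with palladium.

**The C8 stereocentre (19 ⇒ 18 ⇒ 17).** The C8–H bond is cut back to enone 17. C10 cannot direct a carbonyl addition at C8, whereas an enone is a good substrate for catalyst-controlled reduction. The forward reduction must distinguish the α-branched alkenyl group from the C9 methylene.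

**C7–C8 (17 ⇒ 12 + 16).** The chain is cut between the ketone and the methylidene carbon. Acyl substitution of the N-methoxy-N-methylamide 12 by vinyllithium 16 gives the enone directly and saves the oxidation that an aldehyde addition would need. Reagent 16 brings C6, C7, C11 and both methyls. It comes from hydrazone 15, made from silyl ether 14 of commercial 3-hydroxy-3-methylbutan-2-one 13, the hydration product of 2-methylbut-3-yn-2-ol. The forward step needs one clean addition without disturbing the C5 bromide.

**Functional-group changes at C8 and C3 (12 ⇒ 11 ⇒ 10 ⇒ 9).** The amide is traced to the auxiliary imide, and the C3 silyl ether to the ketone of β-bromo enone 9. These are C–N and C–O/C–H changes only, and no skeletal bond is touched.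

**The C5–Br bond (9 ⇒ 8).** The vinyl bromide is traced to the carbonyl of vinylogous ester 8 by a 1,3-carbonyl transposition. This is what allows enolate chemistry next to a carbonyl to place a substituent next to the future vinyl bromide. The forward reaction must put bromide on the former carbonyl carbon (C5) and release the ethyl group from O-3, leaving C1 untouched.

**C1–C10 (8 ⇒ 2 + 6).** The last skeletal cut is a Michael disconnection between the α'-carbon of vinylogous ester 2 (through its lithium dienolate 7) and the β-carbon of N-crotonyl imide 6. It makes C1 and C10 in one step from two simple partners. Compound 2 comes from dione 1. Compound 6 comes from crotonic acid 3 and oxazolidinone 4, through mixed anhydride 5. The forward reaction must control both the face of C10 (auxiliary) and the C1/C10 relationship (closed transition state).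

## Roads not taken

Alternative 1: The cut is C7–C8. Aldehyde A1 is a cyclopentenone with a prenyl group on C5 and the C10–C8 aldehyde chain on C1. With Me2AlCl it would undergo an intramolecular carbonyl-ene reaction to give dienone alcohol A2. The merits are real. The ring and both C7 and C8 are made in one step through a cyclic transition state, the enone is present from the start, and no silyl groups or C3 redox steps are needed. The weak points are as follows. Seven-membered ene closures are slower than six-membered ones. The Lewis acid must select the aldehyde over the enone. A2 has the C7/C8 trans arrangement, so C8 must be inverted next to a hindered centre. C11 must then be oxygenated by Markovnikov hydration of the isopropenyl group in the presence of the enone, followed by acetylation. Fair comparison: Alternative 1 reaches the bicycle in fewer steps and probably sets C7 more reliably, through the ring, than an acyclic hydroboration can. Against this, the chosen plan delivers C8 in the correct configuration by reagent control and C11 already oxygenated, so it needs neither an inversion nor a hydration.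

Alternative 2: The cuts are C6–C7 and C9–C10. Rh2(PTAD)4 of the appropriate handedness would convert siloxyvinyl diazo ester A3 into a carbenoid that cyclopropanates the methylidene of diene A4. Cope rearrangement of the cis-divinylcyclopropane then gives cycloheptadiene A5. The merits are convergence, two C–C bonds and the ring in one catalytic step, and catalyst control of C10 without an auxiliary. The weak points all come after the key step. A5 has its alkenes at C1=C5 and C7=C8, so C1, C7 and C8 all still have to be set, by alkene isomerisation with protonation at C1 and by reduction of a tetrasubstituted β-silyloxy acrylate. C11 needs two methyl additions to an ester flanked by an enol ether. The C4 stereocentre of A4 is sacrificed, and A4 is a sensitive exocyclic diene. Fair comparison: Alternative 2 is better in convergence and in catalytic enantiocontrol. Against this, the chosen plan has all four stereocentres in place when the ring closes, and only deprotection, oxidation and acylation remain.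

Alternative 3: The cut is C1–C2, so the five-membered ring is made last. Ph3PAuSbF6 (monovalent gold) in wet acetonitrile would rearrange propargylic pivalate A6 to enone A7 by a Rautenstrauch reaction. The merit is a better endgame than the chosen plan: A7 already has the enone and both oxygens, so no C3 redox is needed, and C1 is set by chirality transfer. The weak point is that the difficulty is moved rather than solved. A6 is a cycloheptene with three stereocentres (C7, C8, C10) that must be built first. Its tertiary propargylic carbon C4 must be a single epimer, because its configuration is relayed to C1. That relay may be matched or mismatched with C10. The tertiary silyl ether must also survive a cationic gold catalyst in wet solvent. Fair comparison: Alternative 3 wins after the key step. Against this, the chosen plan makes the seven-membered ring and C7 in one palladium step on an open-chain precursor assembled from three cheap building blocks.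

Key step: step 13

Assumption: in step 3 the N-crotonyl imide reacts through its lithium-chelated s-cis conformer, in which the (R)-benzyl group covers the Re face of C10; if the open conformer reacted instead, the (S)-auxiliary would be used with no other change.

## Route

Step 1
Reactants: 1 2-methylcyclopentane-1,3-dione
Product: 2 3-ethoxy-2-methylcyclopent-2-en-1-one
Conditions: EtOH, TsOH·H2O (cat.), toluene, reflux, azeotropic removal of water
Reagents that add atoms: ethanol, CCO
Why: Acid-catalysed enol etherification of the cyclic 1,3-dione gives the vinylogous ester, which differentiates the remaining carbonyl (future C5) from the free α'-methylene (future C1).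

Step 2
Reactants: 3 (E)-but-2-enoic acid; 4 (R)-4-benzyloxazolidin-2-one
Product: 6 (R)-4-benzyl-3-[(E)-but-2-enoyl]oxazolidin-2-one, via mixed pivalic anhydride 5 (not isolated)
Conditions: t-BuCOCl, Et3N, THF, –20 °C; then LiCl, 4, –20 °C → rt
Reagents that add atoms: none
Why: Mixed-anhydride N-acylation of the oxazolidinone with LiCl activation is a standard preparation of N-enoyl imides and keeps the (E)-alkene intact.

Step 3
Reactants: 2 3-ethoxy-2-methylcyclopent-2-en-1-one; 6 (R)-4-benzyl-3-[(E)-but-2-enoyl]oxazolidin-2-one
Product: 8 (R)-4-benzyl-3-{(S)-3-[(R)-4-ethoxy-3-methyl-2-oxocyclopent-3-en-1-yl]butanoyl}oxazolidin-2-one, via lithium dienolate 7 (not isolated)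
Conditions: LiN(i-Pr)2, THF, –78 °C; then 6, –78 °C; AcOH quench
Reagents that add atoms: none
Why: Kinetic α'-deprotonation gives cross-conjugated dienolate 7, which adds to the s-cis enoyl imide in a lithium-bridged closed transition state (Michael addition). The benzyl group shields the Re face of C10, so C1 bonds to the Si face (10S); the ring-locked E(O)-enolate keeps the acceptor chain away from C2, which gives the syn C1/C10 relationship (1R).

Step 4
Reactants: 8 (R)-4-benzyl-3-{(S)-3-[(R)-4-ethoxy-3-methyl-2-oxocyclopent-3-en-1-yl]butanoyl}oxazolidin-2-one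
Product: 9 (R)-4-benzyl-3-{(S)-3-[(R)-2-bromo-3-methyl-4-oxocyclopent-2-en-1-yl]butanoyl}oxazolidin-2-one
Conditions: (COBr)2, DMF (cat.), CH2Cl2, 0 °C → rt
Reagents that add atoms: oxalyl bromide, O=C(Br)C(=O)Br
Why: Vilsmeier-type activation of the vinylogous ester acylates the C5 carbonyl oxygen; bromide adds at C5 with loss of CO and CO2 and then removes the ethyl group from the C3 oxocarbenium ion. The halogen therefore ends on C5 and the ketone on C3 (1,3-carbonyl transposition), and C1 is no longer α to a carbonyl.

Step 5
Reactants: 9 (R)-4-benzyl-3-{(S)-3-[(R)-2-bromo-3-methyl-4-oxocyclopent-2-en-1-yl]butanoyl}oxazolidin-2-one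
Product: 10 (R)-4-benzyl-3-{(S)-3-[(1R,4R)-2-bromo-4-hydroxy-3-methylcyclopent-2-en-1-yl]butanoyl}oxazolidin-2-one
Conditions: NaBH4, CeCl3·7H2O, MeOH, –78 °C
Reagents that add atoms: none
Why: Luche reduction gives clean 1,2-reduction of the β-bromo enone at a temperature at which the imide is untouched. Hydride should enter anti to the C1 side chain to give mainly the cis (3R) alcohol; the C3 configuration is immaterial because C3 is re-oxidised later.

Step 6
Reactants: 10 (R)-4-benzyl-3-{(S)-3-[(1R,4R)-2-bromo-4-hydroxy-3-methylcyclopent-2-en-1-yl]butanoyl}oxazolidin-2-one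
Product: 11 (R)-4-benzyl-3-{(S)-3-[(1R,4R)-2-bromo-4-(tert-butyldimethylsilyloxy)-3-methylcyclopent-2-en-1-yl]butanoyl}oxazolidin-2-one
Conditions: TBSCl, imidazole, DMF, rt
Reagents that add atoms: tert-butyldimethylsilyl chloride, CC(C)(C)[Si](C)(C)Cl
Why: Standard silylation of a secondary allylic alcohol; the silyl ether masks C3 against the organolithium, hydride and borane reagents that follow.

Step 7
Reactants: 11 (R)-4-benzyl-3-{(S)-3-[(1R,4R)-2-bromo-4-(tert-butyldimethylsilyloxy)-3-methylcyclopent-2-en-1-yl]butanoyl}oxazolidin-2-one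
Product: 12 (S)-3-[(1R,4R)-2-bromo-4-(tert-butyldimethylsilyloxy)-3-methylcyclopent-2-en-1-yl]-N-methoxy-N-methylbutanamide
Conditions: MeNHOMe·HCl, AlMe3, CH2Cl2, –10 → 0 °C
Reagents that add atoms: N,O-dimethylhydroxylamine hydrochloride, CNOC.Cl
Why: Aluminium amide transamination attacks the exocyclic imide carbonyl, which has an unhindered α-methylene, and releases the auxiliary for recovery. The resulting N-methoxy-N-methylamide accepts exactly one organolithium.

Step 8
Reactants: 13 3-hydroxy-3-methylbutan-2-one
Product: 14 3-methyl-3-(triethylsilyloxy)butan-2-one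
Conditions: TESOTf, 2,6-lutidine, CH2Cl2, –78 → 0 °C
Reagents that add atoms: triethylsilyl trifluoromethanesulfonate, CC[Si](CC)(CC)OS(=O)(=O)C(F)(F)F
Why: Silyl triflate with a hindered base silylates the tertiary hydroxyl; the triethylsilyl ether withstands the strongly basic steps and is removed later by fluoride together with the other silyl groups.

Step 9
Reactants: 14 3-methyl-3-(triethylsilyloxy)butan-2-one
Product: 15 (E)-N'-[3-methyl-3-(triethylsilyloxy)butan-2-ylidene]-2,4,6-triisopropylbenzenesulfonohydrazide
Conditions: 2,4,6-(i-Pr)3C6H2SO2NHNH2, THF, rt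
Reagents that add atoms: 2,4,6-triisopropylbenzenesulfonohydrazide, CC(C)c1cc(C(C)C)c(S(=O)(=O)NN)c(C(C)C)c1
Why: Condensation of the ketone with the arylsulfonyl hydrazide; the N–N bond lies anti to the quaternary carbon and therefore syn to the methyl group that has to be deprotonated.

Step 10
Reactants: 15 (E)-N'-[3-methyl-3-(triethylsilyloxy)butan-2-ylidene]-2,4,6-triisopropylbenzenesulfonohydrazide; 12 (S)-3-[(1R,4R)-2-bromo-4-(tert-butyldimethylsilyloxy)-3-methylcyclopent-2-en-1-yl]-N-methoxy-N-methylbutanamide
Product: 17 (6S)-6-[(1R,4R)-2-bromo-4-(tert-butyldimethylsilyloxy)-3-methylcyclopent-2-en-1-yl]-2-methyl-3-methylidene-2-(triethylsilyloxy)heptan-4-one, via vinyllithium 16 (not isolated)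
Conditions: n-BuLi (2 equiv), THF, –78 → 0 °C; then 12, –78 °C; aq. NH4Cl
Reagents that add atoms: none
Why: Shapiro reaction: double deprotonation (N–H, then the methyl group, the only α-C–H set) followed by loss of sulfinate and N2 gives the 1,1-disubstituted vinyllithium 16. It adds once to the N-methoxy-N-methylamide through the chelated tetrahedral intermediate; at –78 °C acylation should outrun lithium–bromine exchange at the hindered C5 bromide.

Step 11
Reactants: 17 (6S)-6-[(1R,4R)-2-bromo-4-(tert-butyldimethylsilyloxy)-3-methylcyclopent-2-en-1-yl]-2-methyl-3-methylidene-2-(triethylsilyloxy)heptan-4-one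
Product: 18 (4R,6S)-6-[(1R,4R)-2-bromo-4-(tert-butyldimethylsilyloxy)-3-methylcyclopent-2-en-1-yl]-2-methyl-3-methylidene-2-(triethylsilyloxy)heptan-4-ol
Conditions: (S)-2-methyl-CBS-oxazaborolidine (cat.), catecholborane, toluene, –78 °C
Reagents that add atoms: none
Why: Corey–Bakshi–Shibata reduction: the oxazaborolidine binds the ketone lone pair on the side of the smaller C9 methylene and treats the α-branched alkenyl group as the large substituent, which with the (S)-catalyst should give the 8R alcohol. Catecholborane at low temperature leaves the alkene and the bromide alone.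

Step 12
Reactants: 18 (4R,6S)-6-[(1R,4R)-2-bromo-4-(tert-butyldimethylsilyloxy)-3-methylcyclopent-2-en-1-yl]-2-methyl-3-methylidene-2-(triethylsilyloxy)heptan-4-ol
Product: 19 (4R,6S)-6-[(1R,4R)-2-bromo-4-(tert-butyldimethylsilyloxy)-3-methylcyclopent-2-en-1-yl]-4-(tert-butyldimethylsilyloxy)-2-methyl-3-methylidene-2-(triethylsilyloxy)heptane
Conditions: TBSOTf, 2,6-lutidine, CH2Cl2, –78 → 0 °C
Reagents that add atoms: tert-butyldimethylsilyl trifluoromethanesulfonate, CC(C)(C)[Si](C)(C)OS(=O)(=O)C(F)(F)F
Why: Silyl triflate silylation of the hindered secondary allylic alcohol; a silyl ether at C8 is the directing group for which anti-selective 9-BBN hydroboration of 1,1-disubstituted allylic ethers is documented.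

Step 13
Reactants: 19 (4R,6S)-6-[(1R,4R)-2-bromo-4-(tert-butyldimethylsilyloxy)-3-methylcyclopent-2-en-1-yl]-4-(tert-butyldimethylsilyloxy)-2-methyl-3-methylidene-2-(triethylsilyloxy)heptane
Product: 21 (1R,3R,7S,8R,10S)-3,8-bis(tert-butyldimethylsilyloxy)-11-(triethylsilyloxy)guai-4-ene, via B-alkyl-9-BBN 20 (not isolated)
Conditions: 9-BBN, THF, rt → 50 °C; then Pd(dppf)Cl2 (cat.), AsPh3, Cs2CO3, DMF/THF/H2O, 50 °C, high dilution
Reagents that add atoms: none
Why: 9-BBN adds syn and anti-Markovnikov to C6=C7, the only alkene with a free terminus, placing boron on C6 and hydrogen on C7 to give 20; the tetrasubstituted bromoalkene and the silyl ethers are inert. Zerovalent palladium formed from Pd(dppf)Cl2 then inserts into the C5–Br bond, the base-activated primary alkylborane transfers C6 to palladium, and reductive elimination forms C5–C6. The closest known reaction type is the one-pot hydroboration/intramolecular B-alkyl Suzuki–Miyaura cyclisation of alkenyl vinyl halides. The seven-membered ring closes by reductive elimination from an eight-membered palladacycle, an sp2–sp3 closure helped by the wide bite angle of dppf (against β-hydride elimination) and by high dilution (against dimerisation). The new stereocentre C7 is controlled by the neighbouring C8 silyloxy stereocentre: in the staggered transition state with the C8 hydrogen inside, the C9 chain anti to the incoming borane and the silyloxy group outside, hydrogen reaches the Re face of C7 (priorities C11 > C8 > C6), which is the 1,2-anti outcome and places C11 cis to the C8 oxygen in the ring (7S). The step therefore needs diastereofacial selectivity in the hydroboration, and the substrate provides it through a single allylic stereocentre bearing a silyl ether, reinforced by the bulk of 9-BBN. No enolate or cation is formed, so C1, C8 and C10 are not at risk, and boron on C6 has no β-heteroatom that could be eliminated.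

Step 14
Reactants: 21 (1R,3R,7S,8R,10S)-3,8-bis(tert-butyldimethylsilyloxy)-11-(triethylsilyloxy)guai-4-ene
Product: 22 (1R,3R,7S,8R,10S)-guai-4-ene-3,8,11-triol
Conditions: n-Bu4NF, THF, rt → 45 °C
Reagents that add atoms: none
Why: Fluoride cleaves all three silyl ethers, with warming for the tertiary and the hindered secondary one; the non-acidic conditions avoid ionisation of the allylic C3 and tertiary C11 alcohols.

Step 15
Reactants: 22 (1R,3R,7S,8R,10S)-guai-4-ene-3,8,11-triol
Product: 23 (1R,7S,8R,10S)-8,11-dihydroxyguai-4-en-3-one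
Conditions: MnO2, CH2Cl2, rt
Reagents that add atoms: none
Why: MnO2 oxidises only the allylic C3 alcohol; the conjugated enone is restored under neutral conditions that do not epimerise C1 and leave the C8 and C11 hydroxyls untouched.

Step 16
Reactants: 23 (1R,7S,8R,10S)-8,11-dihydroxyguai-4-en-3-one
Product: 24 (1R,7S,8R,10S)-11-hydroxy-3-oxoguai-4-en-8-yl propanoate
Conditions: (EtCO)2O, DMAP (cat.), Et3N, CH2Cl2, 0 °C
Reagents that add atoms: propanoic anhydride, CCC(=O)OC(=O)CC
Why: DMAP-catalysed acylation at low temperature distinguishes the secondary C8 hydroxyl from the tertiary C11 hydroxyl.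

Step 17
Reactants: 24 (1R,7S,8R,10S)-11-hydroxy-3-oxoguai-4-en-8-yl propanoate
Product: 25 (1R,7S,8R,10S)-11-acetoxy-3-oxoguai-4-en-8-yl propanoate
Conditions: Ac2O, DMAP, Et3N, CH2Cl2, 40 °C
Reagents that add atoms: acetic anhydride, CC(=O)OC(C)=O
Why: Nucleophilic-catalysis acetylation of the tertiary alcohol with excess anhydride and mild warming completes the target; the propanoyl group is thermodynamically better placed on the secondary oxygen, which disfavours its migration to O-11.

## Compound list

1 | 2-methylcyclopentane-1,3-dione | CC1C(=O)CCC1=O | starting material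
2 | 3-ethoxy-2-methylcyclopent-2-en-1-one | CCOC1=C(C)C(=O)CC1 | intermediate
3 | (E)-but-2-enoic acid (crotonic acid) | C/C=C/C(=O)O | starting material
4 | (R)-4-benzyloxazolidin-2-one | O=C1N[C@H](Cc2ccccc2)CO1 | starting material
5 | (E)-but-2-enoic 2,2-dimethylpropanoic anhydride | C/C=C/C(=O)OC(=O)C(C)(C)C | intermediate (not isolated)
6 | (R)-4-benzyl-3-[(E)-but-2-enoyl]oxazolidin-2-one | C/C=C/C(=O)N1[C@H](Cc2ccccc2)COC1=O | intermediate
7 | lithium 4-ethoxy-5-methylcyclopenta-1,4-dien-1-olate | CCOC1=C(C)C(O[Li])=CC1 | intermediate (not isolated)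
8 | (R)-4-benzyl-3-{(S)-3-[(R)-4-ethoxy-3-methyl-2-oxocyclopent-3-en-1-yl]butanoyl}oxazolidin-2-one | CCOC1=C(C)C(=O)[C@@H]([C@@H](C)CC(=O)N2[C@H](Cc3ccccc3)COC2=O)C1 | intermediate
9 | (R)-4-benzyl-3-{(S)-3-[(R)-2-bromo-3-methyl-4-oxocyclopent-2-en-1-yl]butanoyl}oxazolidin-2-one | CC1=C(Br)[C@@H]([C@@H](C)CC(=O)N2[C@H](Cc3ccccc3)COC2=O)CC1=O | intermediate
10 | (R)-4-benzyl-3-{(S)-3-[(1R,4R)-2-bromo-4-hydroxy-3-methylcyclopent-2-en-1-yl]butanoyl}oxazolidin-2-one | CC1=C(Br)[C@@H]([C@@H](C)CC(=O)N2[C@H](Cc3ccccc3)COC2=O)C[C@H]1O | intermediate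
11 | (R)-4-benzyl-3-{(S)-3-[(1R,4R)-2-bromo-4-(tert-butyldimethylsilyloxy)-3-methylcyclopent-2-en-1-yl]butanoyl}oxazolidin-2-one | CC1=C(Br)[C@@H]([C@@H](C)CC(=O)N2[C@H](Cc3ccccc3)COC2=O)C[C@H]1O[Si](C)(C)C(C)(C)C | intermediate
12 | (S)-3-[(1R,4R)-2-bromo-4-(tert-butyldimethylsilyloxy)-3-methylcyclopent-2-en-1-yl]-N-methoxy-N-methylbutanamide | CC1=C(Br)[C@@H]([C@@H](C)CC(=O)N(C)OC)C[C@H]1O[Si](C)(C)C(C)(C)C | intermediate
13 | 3-hydroxy-3-methylbutan-2-one | CC(=O)C(C)(C)O | starting material
14 | 3-methyl-3-(triethylsilyloxy)butan-2-one | CC(=O)C(C)(C)O[Si](CC)(CC)CC | intermediate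
15 | (E)-N'-[3-methyl-3-(triethylsilyloxy)butan-2-ylidene]-2,4,6-triisopropylbenzenesulfonohydrazide | C/C(=N\NS(=O)(=O)c1c(C(C)C)cc(C(C)C)cc1C(C)C)C(C)(C)O[Si](CC)(CC)CC | intermediate
16 | [3-methyl-3-(triethylsilyloxy)but-1-en-2-yl]lithium | [Li]C(=C)C(C)(C)O[Si](CC)(CC)CC | intermediate (not isolated)
17 | (6S)-6-[(1R,4R)-2-bromo-4-(tert-butyldimethylsilyloxy)-3-methylcyclopent-2-en-1-yl]-2-methyl-3-methylidene-2-(triethylsilyloxy)heptan-4-one | CC1=C(Br)[C@@H]([C@@H](C)CC(=O)C(=C)C(C)(C)O[Si](CC)(CC)CC)C[C@H]1O[Si](C)(C)C(C)(C)C | intermediate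
18 | (4R,6S)-6-[(1R,4R)-2-bromo-4-(tert-butyldimethylsilyloxy)-3-methylcyclopent-2-en-1-yl]-2-methyl-3-methylidene-2-(triethylsilyloxy)heptan-4-ol | CC1=C(Br)[C@@H]([C@@H](C)C[C@@H](O)C(=C)C(C)(C)O[Si](CC)(CC)CC)C[C@H]1O[Si](C)(C)C(C)(C)C | intermediate
19 | (4R,6S)-6-[(1R,4R)-2-bromo-4-(tert-butyldimethylsilyloxy)-3-methylcyclopent-2-en-1-yl]-4-(tert-butyldimethylsilyloxy)-2-methyl-3-methylidene-2-(triethylsilyloxy)heptane | CC1=C(Br)[C@@H]([C@@H](C)C[C@@H](O[Si](C)(C)C(C)(C)C)C(=C)C(C)(C)O[Si](CC)(CC)CC)C[C@H]1O[Si](C)(C)C(C)(C)C | intermediate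
20 | 9-{(2S,3R,5S)-5-[(1R,4R)-2-bromo-4-(tert-butyldimethylsilyloxy)-3-methylcyclopent-2-en-1-yl]-3-(tert-butyldimethylsilyloxy)-2-[2-(triethylsilyloxy)propan-2-yl]hexyl}-9-borabicyclo[3.3.1]nonane | CC1=C(Br)[C@@H]([C@@H](C)C[C@@H](O[Si](C)(C)C(C)(C)C)[C@H](CB2C3CCCC2CCC3)C(C)(C)O[Si](CC)(CC)CC)C[C@H]1O[Si](C)(C)C(C)(C)C | intermediate (not isolated)
21 | (1R,3R,7S,8R,10S)-3,8-bis(tert-butyldimethylsilyloxy)-11-(triethylsilyloxy)guai-4-ene | CC(C)(C)[Si](C)(C)O[C@@H]1C[C@H](C)[C@H]2C[C@@H](O[Si](C)(C)C(C)(C)C)C(C)=C2C[C@@H]1C(C)(C)O[Si](CC)(CC)CC | intermediate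
22 | (1R,3R,7S,8R,10S)-guai-4-ene-3,8,11-triol | O[C@@H]1C[C@H](C)[C@H]2C[C@@H](O)C(C)=C2C[C@@H]1C(C)(C)O | intermediate
23 | (1R,7S,8R,10S)-8,11-dihydroxyguai-4-en-3-one | O[C@@H]1C[C@H](C)[C@H]2CC(=O)C(C)=C2C[C@@H]1C(C)(C)O | intermediate
24 | (1R,7S,8R,10S)-11-hydroxy-3-oxoguai-4-en-8-yl propanoate | CCC(=O)O[C@@H]1C[C@H](C)[C@H]2CC(=O)C(C)=C2C[C@@H]1C(C)(C)O | intermediate
25 | (1R,7S,8R,10S)-11-acetoxy-3-oxoguai-4-en-8-yl propanoate | CCC(=O)O[C@@H]1C[C@H](C)[C@H]2CC(=O)C(C)=C2C[C@@H]1C(C)(C)OC(C)=O | target

## Step count and least certain steps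

Total: 17 steps. Longest linear sequence: 14 steps (1 → 2 → 8 → 9 → 10 → 11 → 12 → 17 → 18 → 19 → 21 → 22 → 23 → 24 → 25).

**Step 13 (key step).** The most likely failure is delivery of hydrogen to the wrong face of C7, that is, eroded or reversed facial selectivity. C7 carries the fully substituted C11, and allylic 1,2-strain between C11 and the C8 substituents may push the silyloxy group out of the outside position, so the borane may then prefer the other face. A lesser risk is β-hydride elimination or protodeboronation competing with closure of the hindered palladacycle. The fallback relays the stereochemistry through C8. It sets out from 17. Reduction with the (R)-oxazaborolidine and catecholborane gives (4S,6S)-6-[(1R,4R)-2-bromo-4-(tert-butyldimethylsilyloxy)-3-methylcyclopent-2-en-1-yl]-2-methyl-3-methylidene-2-(triethylsilyloxy)heptan-4-ol F1, which is silylated to the C8-epimeric tris-silyl ether F2. If the intrinsic preference is 1,2-syn, hydroboration of F2 puts hydrogen on the same absolute face of C7 and gives the (2S,3S,5S)-B-alkyl-9-BBN F3, and the same coupling gives (1R,3R,7S,8S,10S)-3,8-bis(tert-butyldimethylsilyloxy)-11-(triethylsilyloxy)guai-4-ene F4. Fluoride gives (1R,3R,7S,8S,10S)-guai-4-ene-3,8,11-triol F5 and MnO2 gives (1R,7S,8S,10S)-8,11-dihydroxyguai-4-en-3-one F6. Mitsunobu esterification of F6 with propanoic acid (PPh3, diisopropyl azodicarboxylate) then inverts C8 and installs the propanoate in one operation. The fallback comes back to the route at 24.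

**Step 3.** The most likely failure is incomplete control of the C1/C10 relationship. The small cyclopentenone dienolate discriminates only moderately between the two closed transition states, and lithium aggregates may not hold the imide in a single conformer. The fallback sets out from 2 and 6 as in step 3 but accepts the mixture. The C1 epimer, (R)-4-benzyl-3-{(S)-3-[(S)-4-ethoxy-3-methyl-2-oxocyclopent-3-en-1-yl]butanoyl}oxazolidin-2-one F7, is separated. C1 is α to the ketone at this stage only, so F7 is re-equilibrated with DBU in toluene and recycled. The fallback comes back to the route at 8.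

**Step 4.** The most likely failure is bromide attack at C3 instead of C5 (substitution without transposition) or slow loss of the ethyl group, during which acidic species could erode C1. The fallback uses a vinylogous amide, for which halide attack at the carbonyl carbon is secure. It sets out from 1. Condensation with pyrrolidine gives 2-methyl-3-(pyrrolidin-1-yl)cyclopent-2-en-1-one F8. α'-Lithiation of F8 and addition to 6, as in step 3, gives (R)-4-benzyl-3-{(S)-3-[(R)-3-methyl-2-oxo-4-(pyrrolidin-1-yl)cyclopent-3-en-1-yl]butanoyl}oxazolidin-2-one F9. Oxalyl bromide converts F9 into 1-{(4R)-4-[(S)-4-((R)-4-benzyl-2-oxooxazolidin-3-yl)-4-oxobutan-2-yl]-3-bromo-2-methylcyclopent-2-en-1-ylidene}pyrrolidin-1-ium bromide F10. Hydrolysis of F10 in aqueous NaOAc comes back to the route at 9.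

**Step 10.** The most likely failure is lithium–bromine exchange between 16 and the C5 bromide, or deprotonation of C9 by the hindered, basic vinyllithium, which would return the amide and the protonated alkene. The fallback sets out from 12. Reduction with i-Bu2AlH gives (S)-3-[(1R,4R)-2-bromo-4-(tert-butyldimethylsilyloxy)-3-methylcyclopent-2-en-1-yl]butanal F11. The organocerium reagent made from 16 and CeCl3 is less basic and does not exchange halogen. It adds to F11 to give the C8-epimeric alcohols, 18 together with its epimer F1. Dess–Martin oxidation of this mixture comes back to the route at 17.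

**Step 17.** The most likely failure is slow acetylation of the hindered tertiary hydroxyl. This would leave time for propanoyl migration from O-8 to O-11 followed by acetylation of the freed secondary hydroxyl (ester scrambling), or for dienyl acetate formation at the enone. The fallback installs the tertiary ester first, while O-8 is still masked. It sets out from 21. Selective solvolysis of the triethylsilyl ether (PPTS, MeOH) gives (1R,3R,7S,8R,10S)-3,8-bis(tert-butyldimethylsilyloxy)guai-4-en-11-ol F12. Acetylation (Ac2O, DMAP, 50 °C) gives the 11-acetate F13. Buffered HF·pyridine gives (1R,3R,7S,8R,10S)-3,8-dihydroxyguai-4-en-11-yl acetate F14 and MnO2 gives (1R,7S,8R,10S)-8-hydroxy-3-oxoguai-4-en-11-yl acetate F15. Fast propanoylation of F15 ((EtCO)2O, DMAP, 0 °C) comes back to the route at 25.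

## Further compounds

F1 | step 13 | (4S,6S)-6-[(1R,4R)-2-bromo-4-(tert-butyldimethylsilyloxy)-3-methylcyclopent-2-en-1-yl]-2-methyl-3-methylidene-2-(triethylsilyloxy)heptan-4-ol | CC1=C(Br)[C@@H]([C@@H](C)C[C@H](O)C(=C)C(C)(C)O[Si](CC)(CC)CC)C[C@H]1O[Si](C)(C)C(C)(C)C
F2 | step 13 | (4S,6S)-6-[(1R,4R)-2-bromo-4-(tert-butyldimethylsilyloxy)-3-methylcyclopent-2-en-1-yl]-4-(tert-butyldimethylsilyloxy)-2-methyl-3-methylidene-2-(triethylsilyloxy)heptane | CC1=C(Br)[C@@H]([C@@H](C)C[C@H](O[Si](C)(C)C(C)(C)C)C(=C)C(C)(C)O[Si](CC)(CC)CC)C[C@H]1O[Si](C)(C)C(C)(C)C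
F3 | step 13 | 9-{(2S,3S,5S)-5-[(1R,4R)-2-bromo-4-(tert-butyldimethylsilyloxy)-3-methylcyclopent-2-en-1-yl]-3-(tert-butyldimethylsilyloxy)-2-[2-(triethylsilyloxy)propan-2-yl]hexyl}-9-borabicyclo[3.3.1]nonane | CC1=C(Br)[C@@H]([C@@H](C)C[C@H](O[Si](C)(C)C(C)(C)C)[C@H](CB2C3CCCC2CCC3)C(C)(C)O[Si](CC)(CC)CC)C[C@H]1O[Si](C)(C)C(C)(C)C
F4 | step 13 | (1R,3R,7S,8S,10S)-3,8-bis(tert-butyldimethylsilyloxy)-11-(triethylsilyloxy)guai-4-ene | CC(C)(C)[Si](C)(C)O[C@H]1C[C@H](C)[C@H]2C[C@@H](O[Si](C)(C)C(C)(C)C)C(C)=C2C[C@@H]1C(C)(C)O[Si](CC)(CC)CC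
F5 | step 13 | (1R,3R,7S,8S,10S)-guai-4-ene-3,8,11-triol | O[C@H]1C[C@H](C)[C@H]2C[C@@H](O)C(C)=C2C[C@@H]1C(C)(C)O
F6 | step 13 | (1R,7S,8S,10S)-8,11-dihydroxyguai-4-en-3-one | O[C@H]1C[C@H](C)[C@H]2CC(=O)C(C)=C2C[C@@H]1C(C)(C)O
F7 | step 3 | (R)-4-benzyl-3-{(S)-3-[(S)-4-ethoxy-3-methyl-2-oxocyclopent-3-en-1-yl]butanoyl}oxazolidin-2-one | CCOC1=C(C)C(=O)[C@H]([C@@H](C)CC(=O)N2[C@H](Cc3ccccc3)COC2=O)C1
F8 | step 4 | 2-methyl-3-(pyrrolidin-1-yl)cyclopent-2-en-1-one | CC1=C(N2CCCC2)CCC1=O
F9 | step 4 | (R)-4-benzyl-3-{(S)-3-[(R)-3-methyl-2-oxo-4-(pyrrolidin-1-yl)cyclopent-3-en-1-yl]butanoyl}oxazolidin-2-one | CC1=C(N2CCCC2)C[C@H]([C@@H](C)CC(=O)N2[C@H](Cc3ccccc3)COC2=O)C1=O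
F10 | step 4 | 1-{(4R)-4-[(S)-4-((R)-4-benzyl-2-oxooxazolidin-3-yl)-4-oxobutan-2-yl]-3-bromo-2-methylcyclopent-2-en-1-ylidene}pyrrolidin-1-ium bromide | CC1=C(Br)[C@@H]([C@@H](C)CC(=O)N2[C@H](Cc3ccccc3)COC2=O)CC1=[N+]4CCCC4.[Br-]
F11 | step 10 | (S)-3-[(1R,4R)-2-bromo-4-(tert-butyldimethylsilyloxy)-3-methylcyclopent-2-en-1-yl]butanal | CC1=C(Br)[C@@H]([C@@H](C)CC=O)C[C@H]1O[Si](C)(C)C(C)(C)C
F12 | step 17 | (1R,3R,7S,8R,10S)-3,8-bis(tert-butyldimethylsilyloxy)guai-4-en-11-ol | CC(C)(C)[Si](C)(C)O[C@@H]1C[C@H](C)[C@H]2C[C@@H](O[Si](C)(C)C(C)(C)C)C(C)=C2C[C@@H]1C(C)(C)O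
F13 | step 17 | (1R,3R,7S,8R,10S)-3,8-bis(tert-butyldimethylsilyloxy)guai-4-en-11-yl acetate | CC(C)(C)[Si](C)(C)O[C@@H]1C[C@H](C)[C@H]2C[C@@H](O[Si](C)(C)C(C)(C)C)C(C)=C2C[C@@H]1C(C)(C)OC(C)=O
F14 | step 17 | (1R,3R,7S,8R,10S)-3,8-dihydroxyguai-4-en-11-yl acetate | O[C@@H]1C[C@H](C)[C@H]2C[C@@H](O)C(C)=C2C[C@@H]1C(C)(C)OC(C)=O
F15 | step 17 | (1R,7S,8R,10S)-8-hydroxy-3-oxoguai-4-en-11-yl acetate | O[C@@H]1C[C@H](C)[C@H]2CC(=O)C(C)=C2C[C@@H]1C(C)(C)OC(C)=O
A1 | alternative 1 | (3S)-3-[(1R)-3-methyl-2-(3-methylbut-2-en-1-yl)-4-oxocyclopent-2-en-1-yl]butanal | O=CC[C@H](C)[C@H]1CC(=O)C(C)=C1CC=C(C)C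
A2 | alternative 1 | 8-epi-8-hydroxyguaia-4,11-dien-3-one (C7 as in the target, C7/C8 trans) | O[C@H]1C[C@H](C)[C@H]2CC(=O)C(C)=C2C[C@@H]1C(C)=C
A3 | alternative 2 | methyl 3-(tert-butyldimethylsilyloxy)-2-diazobut-3-enoate | COC(=O)C(=[N+]=[N-])C(=C)O[Si](C)(C)C(C)(C)C
A4 | alternative 2 | (E)-1-ethylidene-3-methyl-2-methylidene-4-(tert-butyldimethylsilyloxy)cyclopentane (guaiane C3 and C4 as in A5) | C/C=C1\C[C@@H](O[Si](C)(C)C(C)(C)C)[C@@H](C)C1=C
A5 | alternative 2 | methyl 3,8-bis(tert-butyldimethylsilyloxy)-12,13-dinorguaia-1(5),7-dien-11-oate | CC(C)(C)[Si](C)(C)OC=1C[C@H](C)C=2C[C@@H](O[Si](C)(C)C(C)(C)C)[C@@H](C)C2CC1C(=O)OC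
A6 | alternative 3 | 2-[8-(tert-butyldimethylsilyloxy)-10-methyl-7-(2-(triethylsilyloxy)propan-2-yl)cyclohept-1(5)-en-5-yl]but-3-yn-2-yl pivalate (guaiane numbering; C7, C8, C10 as in the target, C4 epimer to be chosen for the chirality transfer) | CC(C)(C)[Si](C)(C)O[C@@H]1C[C@H](C)C=C(C(C)(OC(=O)C(C)(C)C)C#C)C[C@@H]1C(C)(C)O[Si](CC)(CC)CC
A7 | alternative 3 | (1R,7S,8R,10S)-8-(tert-butyldimethylsilyloxy)-11-(triethylsilyloxy)guai-4-en-3-one | CC(C)(C)[Si](C)(C)O[C@@H]1C[C@H](C)[C@H]2CC(=O)C(C)=C2C[C@@H]1C(C)(C)O[Si](CC)(CC)CC
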